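The tetrahydrofuran ring is dissected into its C5H2–O1–C2H(aryl) triad, a non-stabilised carbonyl ylide, and the C3–C4 edge, the (E)-alkene of an enantiopure γ-aryl-γ-silyloxy enoate. One (3+2) cycloaddition forms C5–C4 and C2–C3, closes the ring and sets C2, C3 and C4: the E-geometry gives the 3,4-trans pair, the exo approach the 2,3-trans pair, and the carbinol stereocentre directs the face. The ylide is released by fluoride from an α-chloro (trimethylsilyl)methyl ether of O-benzylvanillin. Because anti induction is expected, the carbinol is carried in the (S)-form and inverted afterwards by a Mitsunobu reaction; ester reduction and debenzylation finish the synthesis.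

Key step: step 5

Remark on locants: the ring is numbered O1, C2 (aryl), C3 (CH2OH or ester), C4 (carbinol side chain), C5 (CH2); "carbinol carbon" is the exocyclic CH(O)Ar on C4.

Assumption: (S,S)-ProPhenol is taken as the ligand antipode that delivers alcohol 5 in step 2; if the sense of induction is the opposite, (R,R)-ProPhenol is used.

Step 1
Reactants: 1 4-(benzyloxy)-3-methoxybenzaldehyde; 2 (trimethylsilyl)methanol
Product: 3 1-(benzyloxy)-4-{bis[(trimethylsilyl)methoxy]methyl}-2-methoxybenzene
Conditions: 2 (3 equiv), p-TsOH·H2O (cat.), cyclohexane, reflux, Dean–Stark; Et3N quench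
Reagents that add atoms: none
Why: Acid-catalysed acetalisation of the aldehyde with the primary α-silyl alcohol under azeotropic removal of water should give the bis[(trimethylsilyl)methyl] acetal; no stereocentre is formed.

Step 2
Reactants: 1 4-(benzyloxy)-3-methoxybenzaldehyde; 4 methyl propiolate
Product: 5 methyl (R)-4-[4-(benzyloxy)-3-methoxyphenyl]-4-hydroxybut-2-ynoate
Conditions: 4 (3 equiv), Me2Zn (3 equiv), (S,S)-ProPhenol (10 mol %), toluene, 4 °C; aq. NH4Cl
Reagents that add atoms: none
Why: Catalytic enantioselective alkynylation of an aryl aldehyde by a zinc alkynylide held in the dinuclear Zn–ProPhenol complex should set the carbinol stereocentre by reagent control (descriptor R because the alkynyl group outranks the aryl group).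

Step 3
Reactants: 5 methyl (R)-4-[4-(benzyloxy)-3-methoxyphenyl]-4-hydroxybut-2-ynoate
Product: 6 methyl (S,E)-4-[4-(benzyloxy)-3-methoxyphenyl]-4-hydroxybut-2-enoate
Conditions: NaAlH2(OCH2CH2OMe)2 (Red-Al), THF, −72 °C; aq. potassium sodium tartrate
Reagents that add atoms: none
Why: Alkoxide-directed trans-hydroalumination of the γ-hydroxy ynoate followed by protonation should give the (E)-enoate without reducing the ester; the stereocentre is untouched and its descriptor changes from R to S only because the alkenyl group ranks below the aryl group.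

Step 4
Reactants: 6 methyl (S,E)-4-[4-(benzyloxy)-3-methoxyphenyl]-4-hydroxybut-2-enoate
Product: 7 methyl (S,E)-4-[4-(benzyloxy)-3-methoxyphenyl]-4-[(triisopropylsilyl)oxy]but-2-enoate
Conditions: i-Pr3SiOTf, 2,6-lutidine, CH2Cl2, 0 °C
Reagents that add atoms: triisopropylsilyl trifluoromethanesulfonate, CC(C)[Si](C(C)C)(C(C)C)OS(=O)(=O)C(F)(F)F
Why: Silylation of the secondary benzylic alcohol with the silyl triflate should give a bulky, non-chelating ether that tolerates CsF and acts as the large electronegative substituent in the key step.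

Step 5
Reactants: 3 1-(benzyloxy)-4-{bis[(trimethylsilyl)methoxy]methyl}-2-methoxybenzene; 7 methyl (S,E)-4-[4-(benzyloxy)-3-methoxyphenyl]-4-[(triisopropylsilyl)oxy]but-2-enoate
Product: 10 methyl (2R,3R,4R)-2-[4-(benzyloxy)-3-methoxyphenyl]-4-{(S)-[4-(benzyloxy)-3-methoxyphenyl][(triisopropylsilyl)oxy]methyl}tetrahydrofuran-3-carboxylate, via α-chloro ether 8 (not isolated), via carbonyl ylide 9 (not isolated)
Conditions: 3 (2 equiv), AcCl, SOCl2 (cat.), CH2Cl2, 0 °C to rt, evaporate; then slow addition of crude 8 to 7, CsF (4 equiv), MeCN, rt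
Reagents that add atoms: none
Why: Acetyl chloride converts acetal 3 into α-chloro ether 8, fluoride then attacks silicon while chloride leaves (1,3-elimination), and the released non-stabilised carbonyl ylide 9 adds suprafacially across the electron-poor alkene of 7 in a concerted but asynchronous [π4s+π2s] (3+2) cycloaddition; the closest known reaction type is the fluoride-induced generation of carbonyl ylides from α-chloroalkyl (trimethylsilyl)methyl ethers and their cycloaddition to acrylates and fumarates. The tetrahydrofuran ring is closed by this intermolecular cycloaddition, which forms C5–C4 and C2–C3 in the same operation (in the stepwise limit a conjugate addition followed by 5-endo-trig closure of the ester enolate onto the benzylic oxocarbenium ion). C3 and C4 should come out trans because the (E)-geometry of 7 is transferred stereospecifically. The face at C4 is controlled by the adjacent (S)-carbinol carbon: with the C–OSi bond antiperiplanar to the incoming CH2 terminus, the C–H bond in the alkene plane and the aryl group outside (the Felkin–Anh-type arrangement known from cuprate additions to (E)-γ-alkoxy enoates), the new C5–C4 bond forms anti to the C–O bond. C2 is controlled by the exo approach of the E-configured ylide, which keeps its aryl group away from the ester and gives the 2,3-trans relation. The step needs regioselectivity, which the polarisation of the ylide secures: the unsubstituted, carbanion-like CH2 terminus bonds to the β-carbon and the benzylic, oxocarbenium-like carbon to the α-carbon of the enoate.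

Step 6
Reactants: 10 methyl (2R,3R,4R)-2-[4-(benzyloxy)-3-methoxyphenyl]-4-{(S)-[4-(benzyloxy)-3-methoxyphenyl][(triisopropylsilyl)oxy]methyl}tetrahydrofuran-3-carboxylate
Product: 11 methyl (2R,3R,4R)-2-[4-(benzyloxy)-3-methoxyphenyl]-4-{(S)-[4-(benzyloxy)-3-methoxyphenyl](hydroxy)methyl}tetrahydrofuran-3-carboxylate
Conditions: Bu4NF, AcOH, THF, rt
Reagents that add atoms: none
Why: Fluoride-mediated cleavage of the silyl ether, buffered with acetic acid to avoid base-induced epimerisation next to the ester, should free the (S)-carbinol, since the lactone that could form with the C3 ester would be trans-fused and too strained.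

Step 7
Reactants: 11 methyl (2R,3R,4R)-2-[4-(benzyloxy)-3-methoxyphenyl]-4-{(S)-[4-(benzyloxy)-3-methoxyphenyl](hydroxy)methyl}tetrahydrofuran-3-carboxylate
Product: 12 methyl (2R,3R,4R)-2-[4-(benzyloxy)-3-methoxyphenyl]-4-{(R)-[4-(benzyloxy)-3-methoxyphenyl][(4-nitrobenzoyl)oxy]methyl}tetrahydrofuran-3-carboxylate
Conditions: 4-O2NC6H4CO2H, PPh3, DIAD, toluene, −20 to 0 °C
Reagents that add atoms: 4-nitrobenzoic acid, O=C(O)c1ccc([N+](=O)[O-])cc1
Why: Mitsunobu reaction: SN2 displacement of the alkoxyphosphonium ion by 4-nitrobenzoate should invert the carbinol carbon from S to R, the acidic pronucleophile and the low temperature favouring the SN2 over the SN1 pathway.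

Step 8
Reactants: 12 methyl (2R,3R,4R)-2-[4-(benzyloxy)-3-methoxyphenyl]-4-{(R)-[4-(benzyloxy)-3-methoxyphenyl][(4-nitrobenzoyl)oxy]methyl}tetrahydrofuran-3-carboxylate
Product: 13 (R)-[4-(benzyloxy)-3-methoxyphenyl]{(3R,4S,5R)-5-[4-(benzyloxy)-3-methoxyphenyl]-4-(hydroxymethyl)tetrahydrofuran-3-yl}methanol
Conditions: i-Bu2AlH (6 equiv), CH2Cl2, −78 to 0 °C; aq. potassium sodium tartrate
Reagents that add atoms: none
Why: Hydride reduction with i-Bu2AlH should convert the methyl ester into the primary alcohol and cleave the 4-nitrobenzoate without affecting the benzyl ethers or any stereocentre.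

Step 9
Reactants: 13 (R)-[4-(benzyloxy)-3-methoxyphenyl]{(3R,4S,5R)-5-[4-(benzyloxy)-3-methoxyphenyl]-4-(hydroxymethyl)tetrahydrofuran-3-yl}methanol
Product: 14 (R)-(4-hydroxy-3-methoxyphenyl)[(3R,4S,5R)-5-(4-hydroxy-3-methoxyphenyl)-4-(hydroxymethyl)tetrahydrofuran-3-yl]methanol
Conditions: H2 (1 atm), 10% Pd/C, EtOAc, rt
Reagents that add atoms: none
Why: Hydrogenolysis of the two aryl benzyl ethers over Pd/C under mild conditions, stopped after the uptake of two equivalents of hydrogen, should spare the benzylic C–O bonds of the ring and of the carbinol and give the target.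

Compound list

1 | 4-(benzyloxy)-3-methoxybenzaldehyde (O-benzylvanillin) | COc1cc(C=O)ccc1OCc1ccccc1 | starting material
2 | (trimethylsilyl)methanol | C[Si](C)(C)CO | starting material
3 | 1-(benzyloxy)-4-{bis[(trimethylsilyl)methoxy]methyl}-2-methoxybenzene | COc1cc(C(OC[Si](C)(C)C)OC[Si](C)(C)C)ccc1OCc1ccccc1 | intermediate
4 | methyl propiolate | C#CC(=O)OC | starting material
5 | methyl (R)-4-[4-(benzyloxy)-3-methoxyphenyl]-4-hydroxybut-2-ynoate | COc1cc([C@@H](O)C#CC(=O)OC)ccc1OCc1ccccc1 | intermediate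
6 | methyl (S,E)-4-[4-(benzyloxy)-3-methoxyphenyl]-4-hydroxybut-2-enoate | COc1cc([C@@H](O)/C=C/C(=O)OC)ccc1OCc1ccccc1 | intermediate
7 | methyl (S,E)-4-[4-(benzyloxy)-3-methoxyphenyl]-4-[(triisopropylsilyl)oxy]but-2-enoate | COc1cc([C@@H](O[Si](C(C)C)(C(C)C)C(C)C)/C=C/C(=O)OC)ccc1OCc1ccccc1 | intermediate
8 | 1-(benzyloxy)-4-{chloro[(trimethylsilyl)methoxy]methyl}-2-methoxybenzene (racemic α-chloro ether, not isolated) | COc1cc(C(Cl)OC[Si](C)(C)C)ccc1OCc1ccccc1 | intermediate
9 | (E)-[4-(benzyloxy)-3-methoxybenzylidene]oxonium methylide (carbonyl ylide, not isolated) | COc1cc(/C=[O+]/[CH2-])ccc1OCc1ccccc1 | intermediate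
10 | methyl (2R,3R,4R)-2-[4-(benzyloxy)-3-methoxyphenyl]-4-{(S)-[4-(benzyloxy)-3-methoxyphenyl][(triisopropylsilyl)oxy]methyl}tetrahydrofuran-3-carboxylate | COc1cc([C@@H](O[Si](C(C)C)(C(C)C)C(C)C)[C@H]2CO[C@@H](c3ccc(OCc4ccccc4)c(OC)c3)[C@@H]2C(=O)OC)ccc1OCc1ccccc1 | intermediate
11 | methyl (2R,3R,4R)-2-[4-(benzyloxy)-3-methoxyphenyl]-4-{(S)-[4-(benzyloxy)-3-methoxyphenyl](hydroxy)methyl}tetrahydrofuran-3-carboxylate | COc1cc([C@@H](O)[C@H]2CO[C@@H](c3ccc(OCc4ccccc4)c(OC)c3)[C@@H]2C(=O)OC)ccc1OCc1ccccc1 | intermediate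
12 | methyl (2R,3R,4R)-2-[4-(benzyloxy)-3-methoxyphenyl]-4-{(R)-[4-(benzyloxy)-3-methoxyphenyl][(4-nitrobenzoyl)oxy]methyl}tetrahydrofuran-3-carboxylate | COc1cc([C@H](OC(=O)c2ccc([N+](=O)[O-])cc2)[C@H]3CO[C@@H](c4ccc(OCc5ccccc5)c(OC)c4)[C@@H]3C(=O)OC)ccc1OCc1ccccc1 | intermediate
13 | (R)-[4-(benzyloxy)-3-methoxyphenyl]{(3R,4S,5R)-5-[4-(benzyloxy)-3-methoxyphenyl]-4-(hydroxymethyl)tetrahydrofuran-3-yl}methanol | COc1cc([C@H](O)[C@H]2CO[C@@H](c3ccc(OCc4ccccc4)c(OC)c3)[C@@H]2CO)ccc1OCc1ccccc1 | intermediate
14 | (R)-(4-hydroxy-3-methoxyphenyl)[(3R,4S,5R)-5-(4-hydroxy-3-methoxyphenyl)-4-(hydroxymethyl)tetrahydrofuran-3-yl]methanol | COc1cc([C@H](O)[C@H]2CO[C@@H](c3ccc(O)c(OC)c3)[C@@H]2CO)ccc1O | target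

Total step count: 9. Longest linear sequence: 8 steps (steps 2 to 9, from 1 and 4); step 1 is the convergent branch.

Steps most likely to fail

Step 5. The ylide may approach the other face of 7 (aryl group inside instead of hydrogen inside), so that the facial selectivity is low or reversed. The β-branched enoate may also trap the short-lived ylide too slowly. The fallback keeps substrate control but in the opposite sense and omits the inversion; it sets out from 1 and 4 and comes back to the route at 13. Alkynylation of 1 with 4 under (R,R)-ProPhenol/Me2Zn should give methyl (S)-4-[4-(benzyloxy)-3-methoxyphenyl]-4-hydroxybut-2-ynoate F1. Red-Al reduction should give methyl (R,E)-4-[4-(benzyloxy)-3-methoxyphenyl]-4-hydroxybut-2-enoate F2. Silylation with i-Pr3SiOTf should give methyl (R,E)-4-[4-(benzyloxy)-3-methoxyphenyl]-4-[(triisopropylsilyl)oxy]but-2-enoate F3. Cycloaddition with ylide 9 (from 3 as in step 5), now through the syn mode, should give methyl (2R,3R,4R)-2-[4-(benzyloxy)-3-methoxyphenyl]-4-{(R)-[4-(benzyloxy)-3-methoxyphenyl][(triisopropylsilyl)oxy]methyl}tetrahydrofuran-3-carboxylate F4. Reduction of the ester with i-Bu2AlH should give {(2R,3S,4R)-2-[4-(benzyloxy)-3-methoxyphenyl]-4-{(R)-[4-(benzyloxy)-3-methoxyphenyl][(triisopropylsilyl)oxy]methyl}tetrahydrofuran-3-yl}methanol F5, and desilylation with Bu4NF should give 13.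

Step 7. Ionisation of the alkoxyphosphonium ion of the electron-rich benzylic alcohol (SN1 pathway) may erode the inversion, and elimination may compete. The fallback replaces substitution by oxidation and reagent-controlled reduction; it sets out from 11 and comes back at 13. Dess–Martin periodinane should give methyl (2R,3R,4R)-4-[4-(benzyloxy)-3-methoxybenzoyl]-2-[4-(benzyloxy)-3-methoxyphenyl]tetrahydrofuran-3-carboxylate F6. Corey–Bakshi–Shibata reduction with (S)-2-methyl-CBS-oxazaborolidine and BH3·SMe2, the aryl group acting as the large substituent, should give methyl (2R,3R,4R)-2-[4-(benzyloxy)-3-methoxyphenyl]-4-{(R)-[4-(benzyloxy)-3-methoxyphenyl](hydroxy)methyl}tetrahydrofuran-3-carboxylate F7. Reduction with i-Bu2AlH should then give 13.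

Step 2. The zinc alkynylide may add slowly to the electron-rich aldehyde, and the enantioselectivity may be insufficient. The fallback sets the stereocentre by enzymatic kinetic resolution and builds the enoate by cross-metathesis; it sets out from 1 and comes back at 6. Addition of CH2=CHMgBr in THF at 0 °C should give racemic 1-[4-(benzyloxy)-3-methoxyphenyl]prop-2-en-1-ol F8. Candida antarctica lipase B with vinyl acetate should leave (S)-1-[4-(benzyloxy)-3-methoxyphenyl]prop-2-en-1-ol F9 and convert the antipode into (R)-1-[4-(benzyloxy)-3-methoxyphenyl]allyl acetate F10, which is separated. Cross-metathesis of F9 with methyl acrylate (second-generation Hoveyda–Grubbs catalyst, CH2Cl2, 40 °C) should give 6.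

Further compounds

F1 | step 5 | methyl (S)-4-[4-(benzyloxy)-3-methoxyphenyl]-4-hydroxybut-2-ynoate | COc1cc([C@H](O)C#CC(=O)OC)ccc1OCc1ccccc1
F2 | step 5 | methyl (R,E)-4-[4-(benzyloxy)-3-methoxyphenyl]-4-hydroxybut-2-enoate | COc1cc([C@H](O)/C=C/C(=O)OC)ccc1OCc1ccccc1
F3 | step 5 | methyl (R,E)-4-[4-(benzyloxy)-3-methoxyphenyl]-4-[(triisopropylsilyl)oxy]but-2-enoate | COc1cc([C@H](O[Si](C(C)C)(C(C)C)C(C)C)/C=C/C(=O)OC)ccc1OCc1ccccc1
F4 | step 5 | methyl (2R,3R,4R)-2-[4-(benzyloxy)-3-methoxyphenyl]-4-{(R)-[4-(benzyloxy)-3-methoxyphenyl][(triisopropylsilyl)oxy]methyl}tetrahydrofuran-3-carboxylate | COc1cc([C@H](O[Si](C(C)C)(C(C)C)C(C)C)[C@H]2CO[C@@H](c3ccc(OCc4ccccc4)c(OC)c3)[C@@H]2C(=O)OC)ccc1OCc1ccccc1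
F5 | step 5 | {(2R,3S,4R)-2-[4-(benzyloxy)-3-methoxyphenyl]-4-{(R)-[4-(benzyloxy)-3-methoxyphenyl][(triisopropylsilyl)oxy]methyl}tetrahydrofuran-3-yl}methanol | COc1cc([C@H](O[Si](C(C)C)(C(C)C)C(C)C)[C@H]2CO[C@@H](c3ccc(OCc4ccccc4)c(OC)c3)[C@@H]2CO)ccc1OCc1ccccc1
F6 | step 7 | methyl (2R,3R,4R)-4-[4-(benzyloxy)-3-methoxybenzoyl]-2-[4-(benzyloxy)-3-methoxyphenyl]tetrahydrofuran-3-carboxylate | COc1cc(C(=O)[C@H]2CO[C@@H](c3ccc(OCc4ccccc4)c(OC)c3)[C@@H]2C(=O)OC)ccc1OCc1ccccc1
F7 | step 7 | methyl (2R,3R,4R)-2-[4-(benzyloxy)-3-methoxyphenyl]-4-{(R)-[4-(benzyloxy)-3-methoxyphenyl](hydroxy)methyl}tetrahydrofuran-3-carboxylate | COc1cc([C@H](O)[C@H]2CO[C@@H](c3ccc(OCc4ccccc4)c(OC)c3)[C@@H]2C(=O)OC)ccc1OCc1ccccc1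
F8 | step 2 | racemic 1-[4-(benzyloxy)-3-methoxyphenyl]prop-2-en-1-ol | COc1cc(C(O)C=C)ccc1OCc1ccccc1
F9 | step 2 | (S)-1-[4-(benzyloxy)-3-methoxyphenyl]prop-2-en-1-ol | COc1cc([C@@H](O)C=C)ccc1OCc1ccccc1
F10 | step 2 | (R)-1-[4-(benzyloxy)-3-methoxyphenyl]allyl acetate | COc1cc([C@H](OC(C)=O)C=C)ccc1OCc1ccccc1
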